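## Structural features

The target is a C2-symmetric dimer of two 7-hydroxyisoflavan units. In each unit a phenolic benzene ring (ring A) is fused to a dihydropyran ring (O1, C2, C3, C4), and a second benzene ring (ring B) is bonded through C1' to C3. The halves are joined only by a diaryl ether oxygen between the two C4' carbons. Each ring B is contiguously tetrasubstituted: C1' carries the pyran, C2' a methoxy group, C3' a free hydroxyl and C4' the bridging oxygen. The only stereocentres are the two C3 carbons, both R. Each is a tertiary benzylic carbon between the C2 and C4 methylene groups, has no neighbouring stereocentre and lies far from its counterpart, so each must be set by a reagent and both with the same sense. The fragile elements are the four electron-rich phenols (the ring B hydroxyl sits in an easily oxidised pyrogallol-type array) and the C3 hydrogen, whose configuration is lost whenever a C3=C4 double bond or a C4 cation can form. The real difficulties are the crowded, differentially protected ring B with its ether bridge, the need to run every transformation twice in one molecule, and the control of two remote stereocentres. The key step exploits the attachment of ring B to C3 and not C2: each C3–C1' bond can be made by shifting ring B from the β- to the α-carbon of an aryl enone, which the para aryloxy and ortho methoxy groups of ring B make easy.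

## Logic of the disconnections

19 from 18: the four phenolic O–H bonds and the two C4–H bonds of 19 are traced back to four O–benzyl bonds and two benzylic C4–O bonds. One hydrogenolysis then unmasks all phenols and removes the carbinol that was needed to set C3. The forward step must not ionise C4, because C3 sits next to the bond being cleaved.

18 from 16, through 17: the C3–H and C4–H bonds of both arms are cut, which leads through the epimerisable α-aryl ketone 17 to the planar 16. One chiral transfer-hydrogenation catalyst can then fix C4 and, by dynamic kinetic resolution, C3. Both stereocentres are thereby traced to an achiral, fully aromatic precursor. The forward step needs enolisation of 17 to outrun ketone reduction, and catalyst control in both arms.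

16 from 14, through 15: the two O1–C2 bonds and the two C2=C3 double bonds are opened to the keto acetals of 14, in which the ring A oxygen ortho to the ketone is still masked. Pyranone closure becomes an acid-triggered acetal exchange and elimination. The acid must cleave the acetal-type protecting group but leave the benzyl ethers.

14 from 13: the two Cα–C1' bonds are cut and ring B is returned to Cβ of an enone. This is the strategic simplification, because 13 is the product of a plain aldol condensation. The forward step needs ring B to migrate in both arms in preference to solvent capture, ring A migration or attack by the ortho oxygen.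

13 from 9 and 12: the two Cα=Cβ double bonds are cut. This splits the molecule into a symmetrical dialdehyde and two equivalents of one methyl ketone. The aldehyde must be non-enolisable and the protecting groups must be base-stable.

12 from 11 from 10: the O–CH2 bonds of the MOM and benzyl groups are cut. The hydrogen bond of the ortho hydroxyl to the ketone allows the para hydroxyl to be benzylated first, and the ortho oxygen then receives the acid-labile group that step 9 removes.

9 from 7, through 8: the two benzyl O–C bonds are cut and the aldehydes are returned to their acetals. The forward step is an ordinary etherification of a hindered phenol followed by an acidic work-up.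

7 from 4, through 5 and 6: the two C–O bonds of the ring B hydroxyls are cut. The carbon concerned lies between the methoxy and the bridging oxygen and is the most acidic ring position, so the hydroxyl can be introduced after the ether bond by metalation, borylation and oxidation. This avoids differentiating three neighbouring hydroxyls and coupling two hindered partners. It requires masked aldehydes and metalation of both rings at that site.

4 from 3: the acetal C–O bonds are cut. The acetals protect the aldehydes from the organolithium and from the peroxide of step 3.

3 from 1 and 2: the diaryl ether C–O bond is cut. The formyl group para to the fluorine, which later becomes Cβ, activates the ring for addition–elimination, and both partners are commercial. The forward step needs only carbonate and heat.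

## Other disconnections considered

Alternative 1: The cut is made at the two C4–C4a bonds, with ring A of each arm carried as a cyclohexenone and aromatised later. Forward, the kinetic lithium enolate of 3-ethoxycyclohex-2-en-1-one A2 (deprotonated at C6) would be alkylated by both primary iodides of the enantioenriched bis-iodide A1 to give the bis(6-alkyl-3-ethoxycyclohexenone) A3. Dehydrogenation, release of the oxygens and closure of the O1–C2 bonds by phenol alkylation would follow.
- In its favour: the C3 stereocentres are already present in A1, where they can be set on a small unit by mature methods. C4 is a methylene group from the outset, so no carbinol has to be removed. No thallium is needed. On these three points the alternative is the better plan, and in being two-directional it is the equal of the chosen one.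
- Against it here: the iodides of A1 are β-branched and carry a benzylic β-hydrogen, so the strongly basic enolate is expected to favour E2 elimination over the slow SN2 reaction, twice. A3 would still need two aromatisations by oxidants beside the electron-rich ring B. It would leave the C7 oxygen as an ethyl ether that must be cleaved beside the C2' methyl ether, and two ring closures would remain.
- Comparison: a polar alkylation that competes with elimination stands against an aryl shift driven by the electron-rich ring B of the substrate itself. The sequence after A3 (aromatisation, dealkylation, cyclisation, hydrogenolysis) is longer than the three steps that follow 14, and A1 is harder to reach than 13.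

Alternative 2: Ring A itself is disconnected. The bonds C4a–C8a, C7–C8 and C6–C7 of each arm are cut, leading to the bis(diazo enone) A4 with an ethynyl ether on each C2 oxygen. Forward, irradiation of A4 would trigger in each arm a Wolff rearrangement to a vinylketene, intramolecular [2+2] addition of the ketene to the alkynyl ether, four-electron opening of the cyclobutenone and six-electron closure of the dienylketene with tautomerisation. Each pyran ring and each ring A would form, to give the benzyl-protected target A5.
- In its favour: six C–C bonds and four rings would form in one operation. The C7 hydroxyl is delivered free and in the right place by the mechanism. The C3 stereocentre is set beforehand and untouched by a pericyclic cascade, and only one hydrogenolysis follows. In bonds and rings built per step, and in the short endgame, the alternative is the better plan.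
- Against it here: A4 combines two vinyl diazo ketones with two terminal alkynyl ethers of primary alcohols. These are laborious to install on a β-branched alcohol and prone to thermal retro-ene fragmentation in the temperature range that the electrocyclic stages usually need. A ketene–alkyne addition closing a six-membered ring through an ether tether has little support. The electron-rich aryl ethers absorb where the diazo ketone does, and the cascade must succeed in both arms.
- Comparison: the same ring system would be reached without redox adjustment at C4, by a concerted and stereochemically safe mechanism. The linear synthesis of A4 (stereocentre, two diazo transfers, two ynol ethers) is expected to be clearly longer than the eight steps to 14, so overall step economy favours the chosen plan.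

Alternative 3: The two C3'–O bonds are cut last, so the whole sequence runs with ring B lacking its hydroxyl. Forward, the bis-isoflavan A6, protected at C7 as triisopropylsilyl ethers, would be lithiated at both C3' positions with sec-butyllithium and TMEDA, trapped as a borate and oxidised with peroxide to the diol A7. The silyl groups would then be removed.
- In its favour: C3' lies between the methoxy and the aryloxy oxygen and is the most acidic position of ring B. No protecting group is needed on ring B, and 3 could enter the condensation directly, which removes steps 2 to 4 of the chosen route. In simplicity of ring B the alternative is better. The reaction type is that of step 3 of the chosen plan, so on mechanism the two are equal.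
- Against it here: at this late stage the base finds further sites. One is C8 of ring A between O1 and the silyloxy group, with the risk of silyl migration from oxygen to carbon. The other is the benzylic C3–H next to the C2' methoxy group, whose removal would epimerise the stereocentre or expel the ring A phenoxide from C2. A double metalation would be tried on the most valuable intermediate, and the ring A benzyl ethers would have to be exchanged for silyl ethers and these removed again.
- Comparison: the three steps saved early are balanced by silylation, hydroxylation and desilylation at the end, so the plans are about equal in step count. The chosen plan places the same metalation on 4, where only the desired site is activated and no stereocentre exists.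

Key step: step 8

Remark on the structures: the substitution patterns of 13 and 14 map onto the target without change (ring B: side chain, then methoxy, then benzyloxy, then bridging oxygen; ring A: ortho MOM ether and para benzyl ether), and the target is read as the (3R,3'R) isomer.

Assumption: RuCl[(R,R)-TsDPEN](p-cymene) is taken to deliver hydride to the chromanone carbonyl with the same sense as to simple aryl alkyl ketones (R carbinol); cis reduction under dynamic kinetic resolution then gives 3R, and the (S,S) catalyst would be used if the sense proved opposite.

## Route

Step 1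
Reactants: 1 4-fluoro-2-methoxybenzaldehyde; 2 4-hydroxy-2-methoxybenzaldehyde
Product: 3 bis(4-formyl-3-methoxyphenyl) ether
Conditions: K2CO3, DMAc, 130 °C, N2
Reagents that add atoms: none
Why: Nucleophilic aromatic substitution by addition–elimination: the phenoxide of 2 attacks C4 of 1, where the para formyl group stabilises the anionic σ-adduct and fluoride is the best leaving group for this mechanism; neither aldehyde is enolisable, so carbonate at this temperature is tolerated.

Step 2
Reactants: 3 bis(4-formyl-3-methoxyphenyl) ether
Product: 4 bis[4-(dimethoxymethyl)-3-methoxyphenyl] ether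
Conditions: HC(OMe)3, MeOH, p-TsOH (cat.), rt to 45 °C; Et3N quench
Reagents that add atoms: trimethyl orthoformate, COC(OC)OC
Why: Acid-catalysed acetalisation driven by the orthoformate as water scavenger; the acetals shield both aldehydes from butyllithium and from Dakin oxidation by the peroxide in step 3.

Step 3
Reactants: 4 bis[4-(dimethoxymethyl)-3-methoxyphenyl] ether
Product: 7 bis[4-(dimethoxymethyl)-2-hydroxy-3-methoxyphenyl] ether, via dilithio bis-acetal 5 (not isolated), via bis(dimethoxyboryl) bis-acetal 6 (not isolated)
Conditions: n-BuLi (2.6 equiv), TMEDA, THF, −78 to −10 °C; B(OMe)3, −78 °C to rt; 30% H2O2, aq NaOH, 0 °C; Na2S2O3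
Reagents that add atoms: hydrogen peroxide, OO (the two hydroxyl oxygens); n-butyllithium, [Li]CCCC (lithium in 5); trimethyl borate, COB(OC)OC (boron groups in 6)
Why: Directed ortho-metalation, borylation and oxidation of the C–B bond (aryl shift from boron to oxygen): in each ring the hydrogen between the methoxy and the aryloxy oxygen is the most acidic and is flanked by two coordinating oxygens, as in a resorcinol diether, so lithiation should occur there and not ortho to a single oxygen or to the acetal; excess peroxide is destroyed before neutralisation so that no free aldehyde meets it.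

Step 4
Reactants: 7 bis[4-(dimethoxymethyl)-2-hydroxy-3-methoxyphenyl] ether
Product: 9 bis[2-(benzyloxy)-4-formyl-3-methoxyphenyl] ether, via bis(benzyl ether) bis-acetal 8 (not isolated)
Conditions: BnBr, K2CO3, DMF, 60 °C; then 2 M HCl, THF, rt
Reagents that add atoms: benzyl bromide, BrCc1ccccc1; water, O (carbonyl oxygens on acetal hydrolysis)
Why: Williamson etherification of the doubly ortho-substituted phenoxides in a dipolar aprotic solvent, followed by hydrolysis of the electron-rich aryl dimethyl acetals, which cleave under mild aqueous acid that leaves benzyl and diaryl ethers untouched.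

Step 5
Reactants: 10 2,4-dihydroxyacetophenone
Product: 11 1-[4-(benzyloxy)-2-hydroxyphenyl]ethan-1-one
Conditions: BnBr (1.05 equiv), K2CO3, acetone, reflux
Reagents that add atoms: benzyl bromide, BrCc1ccccc1
Why: Regioselective Williamson etherification: the ortho hydroxyl is held in a hydrogen bond to the ketone and is much less nucleophilic, so one equivalent of benzyl bromide should react at the para hydroxyl only.

Step 6
Reactants: 11 1-[4-(benzyloxy)-2-hydroxyphenyl]ethan-1-one
Product: 12 1-[4-(benzyloxy)-2-(methoxymethoxy)phenyl]ethan-1-one
Conditions: NaH, MOMCl, DMF, 0 °C to rt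
Reagents that add atoms: chloromethyl methyl ether, COCCl
Why: O-alkylation of the sodium phenoxide, the strong base breaking the chelate; the MOM acetal is stable to the hydroxide of step 7 and is removed by the acid of step 9.

Step 7
Reactants: 9 bis[2-(benzyloxy)-4-formyl-3-methoxyphenyl] ether; 12 1-[4-(benzyloxy)-2-(methoxymethoxy)phenyl]ethan-1-one (2.3 equiv)
Product: 13 bis{2-(benzyloxy)-3-methoxy-4-[(1E)-3-oxo-3-(4-(benzyloxy)-2-(methoxymethoxy)phenyl)prop-1-en-1-yl]phenyl} ether
Conditions: KOH (aq), EtOH/THF, rt
Reagents that add atoms: none
Why: Two-fold Claisen–Schmidt condensation: only 12 can form an enolate and only 9 is a reactive acceptor, and the E1cB dehydration of each aldol gives the conjugated E-enone as the thermodynamic product.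

Step 8
Reactants: 13 bis{2-(benzyloxy)-3-methoxy-4-[(1E)-3-oxo-3-(4-(benzyloxy)-2-(methoxymethoxy)phenyl)prop-1-en-1-yl]phenyl} ether
Product: 14 bis{2-(benzyloxy)-4-[1,1-dimethoxy-3-oxo-3-(4-(benzyloxy)-2-(methoxymethoxy)phenyl)propan-2-yl]-3-methoxyphenyl} ether (mixture of diastereomers)
Conditions: Tl(NO3)3·3H2O (2.5 equiv), MeOH/HC(OMe)3/CH2Cl2, 0 °C to rt; aq NaHCO3, filtration of TlNO3
Reagents that add atoms: methanol, CO (the four methoxy groups)
Why: The trivalent thallium nitrate adds to each enone C=C (oxythallation), methanol taking the benzylic β-carbon, which best carries positive charge thanks to the para aryloxy and ortho methoxy groups of ring B, and thallium the α-carbon. The weak C–Tl bond then ionises with departure of monovalent thallium while ring B bridges Cα and Cβ as a phenonium ion and ends on Cα, forming the C3–C1' bond of that arm; the oxocarbenium ion left at the old β-carbon is trapped by methanol as the dimethyl acetal, the future C2. The closest known reaction type is the oxidative 1,2-aryl rearrangement of 2'-alkoxychalcones to 1,2-diaryl-3,3-dimethoxypropan-1-ones, the standard chemical entry to isoflavones and a copy of the biosynthetic aryl shift. No ring is closed here; both pyranones close in step 9. The two α-carbons become stereocentres without control, which is immaterial because both are planarised in step 9. The step needs migration of ring B to beat simple methoxylation without shift, migration of ring A after ketalisation of the carbonyl (which would give a 2,3-diarylpropanoate ester), and aurone formation by an ortho phenol. This is secured by the electron-rich ring B, by the MOM ether that masks the ortho oxygen and hinders ketalisation, and by keeping the orthoformate to the amount needed for drying, with CH2Cl2 as co-solvent for solubility. The arms are electronically insulated by the ether oxygen, so the second rearrangement should proceed like the first with a slight excess over two equivalents of oxidant.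

Step 9
Reactants: 14 bis{2-(benzyloxy)-4-[1,1-dimethoxy-3-oxo-3-(4-(benzyloxy)-2-(methoxymethoxy)phenyl)propan-2-yl]-3-methoxyphenyl} ether (mixture of diastereomers)
Product: 16 bis{2-(benzyloxy)-4-[7-(benzyloxy)-4-oxo-4H-chromen-3-yl]-3-methoxyphenyl} ether, via bis(2-hydroxyphenyl) keto acetal 15 (not isolated)
Conditions: 10% HCl, MeOH/THF, 60 °C
Reagents that add atoms: none
Why: Acid solvolysis of the MOM acetals frees the ortho phenols, which displace one methoxy group of the neighbouring acetal (6-exo closure through the oxocarbenium ion), and β-elimination of methanol gives the aromatic-like γ-pyranone; this erases the stereocentres of 14, and aryl benzyl ethers and the diaryl ether are stable to these conditions.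

Step 10
Reactants: 16 bis{2-(benzyloxy)-4-[7-(benzyloxy)-4-oxo-4H-chromen-3-yl]-3-methoxyphenyl} ether
Product: 18 bis{2-(benzyloxy)-4-[(3R,4R)-7-(benzyloxy)-4-hydroxychroman-3-yl]-3-methoxyphenyl} ether (cis in each ring), via bis-isoflavanone 17 (not isolated)
Conditions: RuCl[(R,R)-TsDPEN](p-cymene) (10 mol %), HCO2H/Et3N (5:2), EtOAc/DMF, 40 °C
Reagents that add atoms: none
Why: Asymmetric transfer hydrogenation cascade known for isoflavones: the ruthenium hydride first reduces the C2=C3 bond, the resulting α-aryl ketone 17 epimerises rapidly at C3 under the amine, and the catalyst reduces only the C3 epimer that lets hydride reach its preferred carbonyl face anti to ring B (dynamic kinetic resolution), which sets 4R by catalyst control and 3R through the cis relationship. Because the arms react independently, a wrong outcome in one arm gives mainly the separable meso-type diastereomer, so the enantiomeric purity of the C2-symmetric product should exceed that of a single arm.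

Step 11
Reactants: 18 bis{2-(benzyloxy)-4-[(3R,4R)-7-(benzyloxy)-4-hydroxychroman-3-yl]-3-methoxyphenyl} ether
Product: 19 bis{2-hydroxy-4-[(3R)-7-hydroxychroman-3-yl]-3-methoxyphenyl} ether (the target)
Conditions: H2 (3 bar), Pd/C, THF/EtOH, AcOH (5 vol %), rt
Reagents that add atoms: none
Why: Heterogeneous hydrogenolysis cleaves the four benzyl ethers and the two benzylic C4–O bonds, which are activated by the ortho and para oxygens of ring A; C3 carries no heteroatom and is not touched, and weak acid at room temperature avoids ionisation at C4, so the 3R configuration is carried into the target unchanged.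

## Compound list

1 | 4-fluoro-2-methoxybenzaldehyde | COc1cc(F)ccc1C=O | starting material
2 | 4-hydroxy-2-methoxybenzaldehyde | COc1cc(O)ccc1C=O | starting material
3 | bis(4-formyl-3-methoxyphenyl) ether | COc1cc(Oc2ccc(C=O)c(OC)c2)ccc1C=O | intermediate
4 | bis[4-(dimethoxymethyl)-3-methoxyphenyl] ether | COc1cc(Oc2ccc(C(OC)OC)c(OC)c2)ccc1C(OC)OC | intermediate
5 | bis[4-(dimethoxymethyl)-2-lithio-3-methoxyphenyl] ether | COc1c([Li])c(Oc2ccc(C(OC)OC)c(OC)c2[Li])ccc1C(OC)OC | intermediate (not isolated)
6 | bis[2-(dimethoxyboryl)-4-(dimethoxymethyl)-3-methoxyphenyl] ether | COc1c(B(OC)OC)c(Oc2ccc(C(OC)OC)c(OC)c2B(OC)OC)ccc1C(OC)OC | intermediate (not isolated)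
7 | bis[4-(dimethoxymethyl)-2-hydroxy-3-methoxyphenyl] ether | COc1c(O)c(Oc2ccc(C(OC)OC)c(OC)c2O)ccc1C(OC)OC | intermediate
8 | bis[2-(benzyloxy)-4-(dimethoxymethyl)-3-methoxyphenyl] ether | COc1c(OCc2ccccc2)c(Oc2ccc(C(OC)OC)c(OC)c2OCc2ccccc2)ccc1C(OC)OC | intermediate (not isolated)
9 | bis[2-(benzyloxy)-4-formyl-3-methoxyphenyl] ether | COc1c(OCc2ccccc2)c(Oc2ccc(C=O)c(OC)c2OCc2ccccc2)ccc1C=O | intermediate
10 | 2,4-dihydroxyacetophenone | CC(=O)c1ccc(O)cc1O | starting material
11 | 1-[4-(benzyloxy)-2-hydroxyphenyl]ethan-1-one | CC(=O)c1ccc(OCc2ccccc2)cc1O | intermediate
12 | 1-[4-(benzyloxy)-2-(methoxymethoxy)phenyl]ethan-1-one | CC(=O)c1ccc(OCc2ccccc2)cc1OCOC | intermediate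
13 | bis-chalcone, both enones E, MOM and benzyl protected | COc1c(/C=C/C(=O)c2ccc(OCc3ccccc3)cc2OCOC)ccc(Oc2ccc(/C=C/C(=O)c3ccc(OCc4ccccc4)cc3OCOC)c(OC)c2OCc2ccccc2)c1OCc1ccccc1 | intermediate
14 | bis(1,2-diaryl-3,3-dimethoxypropan-1-one), mixture of diastereomers | COc1c(C(C(OC)OC)C(=O)c2ccc(OCc3ccccc3)cc2OCOC)ccc(Oc2ccc(C(C(OC)OC)C(=O)c3ccc(OCc4ccccc4)cc3OCOC)c(OC)c2OCc2ccccc2)c1OCc1ccccc1 | intermediate
15 | bis(2-hydroxyphenyl) keto acetal (14 without the MOM groups) | COc1c(C(C(OC)OC)C(=O)c2ccc(OCc3ccccc3)cc2O)ccc(Oc2ccc(C(C(OC)OC)C(=O)c3ccc(OCc4ccccc4)cc3O)c(OC)c2OCc2ccccc2)c1OCc1ccccc1 | intermediate (not isolated)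
16 | bis{2-(benzyloxy)-4-[7-(benzyloxy)-4-oxo-4H-chromen-3-yl]-3-methoxyphenyl} ether | COc1c(-c2coc3cc(OCc4ccccc4)ccc3c2=O)ccc(Oc2ccc(-c3coc4cc(OCc5ccccc5)ccc4c3=O)c(OC)c2OCc2ccccc2)c1OCc1ccccc1 | intermediate
17 | bis{2-(benzyloxy)-4-[7-(benzyloxy)-4-oxochroman-3-yl]-3-methoxyphenyl} ether, C3 epimers interconverting | COc1c(C2COc3cc(OCc4ccccc4)ccc3C2=O)ccc(Oc2ccc(C3COc4cc(OCc5ccccc5)ccc4C3=O)c(OC)c2OCc2ccccc2)c1OCc1ccccc1 | intermediate (not isolated)
18 | bis{2-(benzyloxy)-4-[(3R,4R)-7-(benzyloxy)-4-hydroxychroman-3-yl]-3-methoxyphenyl} ether | COc1c([C@@H]2COc3cc(OCc4ccccc4)ccc3[C@@H]2O)ccc(Oc2ccc([C@@H]3COc4cc(OCc5ccccc5)ccc4[C@@H]3O)c(OC)c2OCc2ccccc2)c1OCc1ccccc1 | intermediate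
19 | bis{2-hydroxy-4-[(3R)-7-hydroxychroman-3-yl]-3-methoxyphenyl} ether | COc1c([C@@H]2COc3cc(O)ccc3C2)ccc(Oc2ccc([C@@H]3COc4cc(O)ccc4C3)c(OC)c2O)c1O | target

## Step count and least certain steps

Total step count: 11. Longest linear sequence: 9 steps (steps 1 to 4 and 7 to 11); steps 5 and 6 form the short branch that supplies 12.

Step 8 (key step).
- What may go wrong: the nitric acid released from the oxidant may solvolyse a MOM group before that arm has rearranged, and the freed ortho phenol may divert the arm toward aurone-type cyclisation. The ketone may be ketalised so that ring A migrates instead of ring B. The reaction may stop after one arm, or the very electron-rich ring B may be attacked oxidatively.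
- Fallback, from 13 to 16: 13 is epoxidised under Weitz–Scheffer conditions (H2O2, NaOH, MeOH/THF) to the bis(trans-epoxy ketone) F1. BF3·OEt2 in CH2Cl2 opens each epoxide at the benzylic carbon and the aroyl group shifts to that carbon (1,2-acyl migration), giving the bis(2-aryl-3-oxopropanal) F2. HCl in MeOH then removes the MOM groups and dehydrates the cyclic hemiacetals to 16. The same isoflavone skeleton is reached by moving the acyl group instead of ring B, without thallium.

Step 3.
- What may go wrong: the second metalation may remain incomplete, or metalation may occur ortho to an acetal, so that mono-hydroxylated or regioisomeric material forms.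
- Fallback, from 1 to 9: 1 is converted into its dimethyl acetal F3 (HC(OMe)3, MeOH, p-TsOH). Lithiation at −78 °C, where fluorine and methoxy together acidify the hydrogen between them and only one metalation per molecule is needed, then B(OMe)3 and basic H2O2, gives the phenol F4. Benzylation (BnBr, K2CO3) gives the benzyl ether F5 and aqueous acid the fluoro aldehyde F6. Part of F6 is converted into the phenol F7 by displacement of fluoride with the alkoxide of 2-(methylsulfonyl)ethanol (NaH, DMF), which then eliminates to release the phenoxide. F6 and F7 are joined by the addition–elimination of step 1 (K2CO3, DMAc, 130 °C) to give 9.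

Step 10.
- What may go wrong: the cascade may stall after the conjugate reduction in one arm, or ketone reduction may outrun epimerisation at C3, so that trans carbinols and, through mismatched arms, the meso-type isomer accumulate.
- Fallback, from 16 to 19: excess NaBH4 in THF/EtOH reduces 16 to the stereorandom bis(chroman-4-ol) F8. Acid-catalysed dehydration (p-TsOH, toluene, 80 °C) gives the bis(2H-chromene) F9. Asymmetric hydrogenation of the trisubstituted styrene-type double bonds with an iridium phosphinooxazoline complex, [Ir(cod)(PHOX)]BArF, H2 (50 bar), CH2Cl2, using the ligand enantiomer that leads to 3R, gives the tetrabenzyl bis-isoflavan F10. Neutral hydrogenolysis (H2, Pd/C) gives 19. The stereocentre is then set by face-selective addition of hydrogen to an alkene and not by a resolution.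

Step 11.
- What may go wrong: acid-assisted ionisation of the doubly oxygen-activated C4 carbinol, loss of the C3 proton and unselective re-hydrogenation would erode the configuration; the C4–O cleavage may also remain incomplete.
- Fallback, from 18 to 19: 18 is acylated with 1,1'-thiocarbonyldiimidazole to the bis(imidazole-1-carbothioate) F11. Radical Barton–McCombie deoxygenation ((Me3Si)3SiH, Et3B, air, toluene, rt) removes both C4 oxygens without a cation; the C3 hydrogen is anti to the C4 oxygen in the cis carbinol, so thermal syn-elimination is also disfavoured. This gives the tetrabenzyl bis-isoflavan F10, and neutral hydrogenolysis (H2, Pd/C, EtOAc/EtOH) gives 19.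

## Further compounds

F1 | step 8 | bis(trans-2,3-epoxy ketone) derived from 13, mixture of diastereomers | COc1c(C2OC2C(=O)c2ccc(OCc3ccccc3)cc2OCOC)ccc(Oc2ccc(C3OC3C(=O)c3ccc(OCc4ccccc4)cc3OCOC)c(OC)c2OCc2ccccc2)c1OCc1ccccc1
F2 | step 8 | bis(2-aryl-3-aryl-3-oxopropanal), mixture of diastereomers and enol forms | COc1c(C(C=O)C(=O)c2ccc(OCc3ccccc3)cc2OCOC)ccc(Oc2ccc(C(C=O)C(=O)c3ccc(OCc4ccccc4)cc3OCOC)c(OC)c2OCc2ccccc2)c1OCc1ccccc1
F3 | step 3 | 1-(dimethoxymethyl)-4-fluoro-2-methoxybenzene | COc1cc(F)ccc1C(OC)OC
F4 | step 3 | 3-(dimethoxymethyl)-6-fluoro-2-methoxyphenol | COc1c(O)c(F)ccc1C(OC)OC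
F5 | step 3 | 2-(benzyloxy)-4-(dimethoxymethyl)-1-fluoro-3-methoxybenzene | COc1c(OCc2ccccc2)c(F)ccc1C(OC)OC
F6 | step 3 | 3-(benzyloxy)-4-fluoro-2-methoxybenzaldehyde | COc1c(OCc2ccccc2)c(F)ccc1C=O
F7 | step 3 | 3-(benzyloxy)-4-hydroxy-2-methoxybenzaldehyde | COc1c(OCc2ccccc2)c(O)ccc1C=O
F8 | step 10 | bis{2-(benzyloxy)-4-[7-(benzyloxy)-4-hydroxychroman-3-yl]-3-methoxyphenyl} ether, mixture of stereoisomers | COc1c(C2COc3cc(OCc4ccccc4)ccc3C2O)ccc(Oc2ccc(C3COc4cc(OCc5ccccc5)ccc4C3O)c(OC)c2OCc2ccccc2)c1OCc1ccccc1
F9 | step 10 | bis{2-(benzyloxy)-4-[7-(benzyloxy)-2H-chromen-3-yl]-3-methoxyphenyl} ether | COc1c(C2=Cc3ccc(OCc4ccccc4)cc3OC2)ccc(Oc2ccc(C3=Cc4ccc(OCc5ccccc5)cc4OC3)c(OC)c2OCc2ccccc2)c1OCc1ccccc1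
F10 | step 10 | bis{2-(benzyloxy)-4-[(3R)-7-(benzyloxy)chroman-3-yl]-3-methoxyphenyl} ether | COc1c([C@@H]2COc3cc(OCc4ccccc4)ccc3C2)ccc(Oc2ccc([C@@H]3COc4cc(OCc5ccccc5)ccc4C3)c(OC)c2OCc2ccccc2)c1OCc1ccccc1
F11 | step 11 | bis(O-[(3R,4R)-chroman-4-yl] imidazole-1-carbothioate) of 18 | COc1c([C@@H]2COc3cc(OCc4ccccc4)ccc3[C@@H]2OC(=S)n2ccnc2)ccc(Oc2ccc([C@@H]3COc4cc(OCc5ccccc5)ccc4[C@@H]3OC(=S)n3ccnc3)c(OC)c2OCc2ccccc2)c1OCc1ccccc1
A1 | alternative 1 | stereodefined bis-iodide, each arm 1-aryl-1-(iodomethyl)-2-(tert-butyldimethylsilyloxy)ethyl | COc1c([C@@H](CI)CO[Si](C)(C)C(C)(C)C)ccc(Oc2ccc([C@@H](CI)CO[Si](C)(C)C(C)(C)C)c(OC)c2OCc2ccccc2)c1OCc1ccccc1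
A2 | alternative 1 | 3-ethoxycyclohex-2-en-1-one | CCOC1=CC(=O)CCC1
A3 | alternative 1 | bis(6-alkyl-3-ethoxycyclohex-2-enone), mixture at the ring carbon | COc1c([C@@H](CC2CCC(OCC)=CC2=O)CO[Si](C)(C)C(C)(C)C)ccc(Oc2ccc([C@@H](CC3CCC(OCC)=CC3=O)CO[Si](C)(C)C(C)(C)C)c(OC)c2OCc2ccccc2)c1OCc1ccccc1
A4 | alternative 2 | bis(diazo enone) bearing ethynyl ethers | COc1c([C@@H](CC(=[N+]=[N-])C(=O)C=C)COC#C)ccc(Oc2ccc([C@@H](CC(=[N+]=[N-])C(=O)C=C)COC#C)c(OC)c2OCc2ccccc2)c1OCc1ccccc1
A5 | alternative 2 | target with both ring B hydroxyls as benzyl ethers | COc1c([C@@H]2COc3cc(O)ccc3C2)ccc(Oc2ccc([C@@H]3COc4cc(O)ccc4C3)c(OC)c2OCc2ccccc2)c1OCc1ccccc1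
A6 | alternative 3 | bis-isoflavan lacking the C3' oxygens, bis(C7 triisopropylsilyl ether) | COc1c([C@@H]2COc3cc(O[Si](C(C)C)(C(C)C)C(C)C)ccc3C2)ccc(Oc2ccc([C@@H]3COc4cc(O[Si](C(C)C)(C(C)C)C(C)C)ccc4C3)c(OC)c2)c1
A7 | alternative 3 | target as its bis(C7 triisopropylsilyl ether) | COc1c([C@@H]2COc3cc(O[Si](C(C)C)(C(C)C)C(C)C)ccc3C2)ccc(Oc2ccc([C@@H]3COc4cc(O[Si](C(C)C)(C(C)C)C(C)C)ccc4C3)c(OC)c2O)c1O
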